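## The problem

The target 16 is an unsymmetrical biflavone. Flavone 1 consists of ring A (the 5,7-dihydroxylated benzo ring), ring C (its 4-pyranone) and ring B (4-hydroxy-3-methoxyphenyl). Flavone 2 consists of ring D (5,7-dihydroxylated benzo ring), ring F (its 4-pyranone) and ring E (4-hydroxyphenyl), and the halves are joined by one biaryl bond from C8 of ring A to C3' of ring E. That bond is the crux: it must be made at C8 and not at C6 of a phloroglucinol-type ring whose two open positions differ only in which neighbouring oxygen becomes O1, and it is crowded by three ortho substituents. There is no stereocentre, and the biaryl axis has no defined configuration in the target, so no stereochemical information has to be set or relayed. Six phenols must be freed at the end while the one methyl ether on ring B stays, which excludes global demethylation and points to benzyl ethers. The pyranones are opened by hot hydroxide, their C2-C3 double bonds can be reduced, and free phloroglucinol rings are easily oxidised and alkylated, so the heterocycles are built late and the phenols released last. Both ends of the biaryl bond carry an ortho oxygen, the C8a oxygen (the future O1) on ring A and the C4' hydroxyl on ring E. The two rings can therefore be tied through one carbon as a formaldehyde acetal, which holds C8 and C3' at the 1,7-distance of a dibenzo[d,f][1,3]dioxepine.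

## Retrosynthesis

**16 to 15.** All six phenols of 16 are cut back to benzyl ethers in 15. Hydrogenolysis is the only global deprotection that reliably leaves the ring B methyl ether alone, and benzyl ethers are inert to the bases and mild acids used earlier. The forward step must remove six benzyl groups without saturating either pyranone double bond.

**15 to 12 and 2.** Ring F is opened at O1''-C2'' and C2''-C3''. This is the Baker-Venkataraman pattern: diketone 14 comes from aryl ester 13, which comes from acid 12 and ketone 2. It is preferred to an aldol route here because the ring E carbon is already at the acid oxidation level, and because the hydroxyl of 2 has only one ortho substituent and acylates normally. The cut removes a whole flavone and leaves a monoflavone acid. The forward steps need an esterification of a chelated phenol, an intramolecular acyl transfer and an acid-catalysed ring closure that spares benzyl ethers.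

**12 to 9 and 10.** Ring C is opened at O1-C2 and C2-C3, giving chalcone 11 and then methyl ketone 9 and aldehyde 10. The aldol route is chosen for this pyranone because the C8a hydroxyl of 9 sits between the ring E aryl group and the acetyl group and would be hard to acylate, while the acetyl methyl group is unhindered. The strong base of the aldol step also hydrolyses the methyl ester, so the acid needed for the next disconnection appears without a separate step. The forward steps need a crowded ketone to condense and an oxidative ring closure that tolerates benzyl ethers.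

**9 to 7.** The ring E benzyl ether is removed to give diol 8, and the two hydroxyls of 8 are joined through a methylene group in dioxepine 7. In 8 the ring A hydroxyl is hydrogen-bonded to the acetyl group and flanked on both sides, so it stays untouched when the ring E hydroxyl is benzylated. The forward acetal cleavage must take off a diaryl formal under acid mild enough for four functional groups (two benzyl ethers, ester, ketone).

**7 to 6 (key disconnection).** The biaryl bond C8-C3' is cut, which opens the seven-membered ring and leaves diaryl formal 6. Against a cross-coupling of a C8 halide with a ring E boronate, this cut needs no halogenation of ring A (C8 and C6 are hard to tell apart once ring C exists) and no prefunctionalisation of either ring. Against an untethered oxidative coupling, the tether decides the site on both rings. The acetyl group is placed on ring A before this step: it blocks the second position ortho to the tether oxygen, it lowers the tendency of neutral ring A to couple with itself, and it removes a later Friedel-Crafts acylation on a ring bearing benzyl ethers. The forward reaction must oxidise ring A selectively and let the less electron-rich ring E close the ring.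

**6 to 2 and 5, and back to 1 and 3.** The mixed formal 6 is cut at the ring A oxygen-CH2 bond into phenol 2 and chloromethyl ether 5. The electrophilic carbon is placed on the benzoate side because the chlorination that makes 5 from thioacetal 4 would attack an electron-rich ring A. Ether 4 comes from ester 3, and 2 comes from triol 1 by benzylation of the two hydroxyls that are not locked in the chelate. Compound 2 is used twice, as ring A here and as ring D in the esterification to 13.

## Roads not taken

**Alternative 1:** Ring E is cut at C2'-C3' and C1'-C6'. In the forward direction, flavone 1 bearing a silyloxydiene at C8 (A2) adds to ethynylchromone A3, and a quinone oxidant in the same pot aromatises the cyclohexadiene to the silyl-protected pentabenzyl biflavone A1.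
- Merits: two finished halves meet in one step; the biaryl bond is never made by coupling; the donor and acceptor groups fix the orientation so that the silyloxy carbon ends up para to the chromone.
- Weak points: A2 needs a four-carbon enone chain grown on C8 of a complete flavone and then a geometry-selective silyl enol ether formation beside a polymerisable vinyl ketone. Its diene terminus carries an aryl group twisted by two ortho oxygens. A3 is activated only through vinylogy to the pyranone carbonyl, so heat is needed, at which dienol ethers can shift hydrogen.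
- Comparison: this road is more convergent than the chosen one, and its bond formation rests on a well-understood pericyclic reaction rather than an unproven electrolysis. The chosen plan sets against this purchasable aromatic rings, no labile diene, and a single hazard at step 5, early enough that failure costs little and a known palladium-catalysed closure on the same tether can take over.

**Alternative 2:** Ring A is cut at C8-C8a, C6-C7 and C4a-C8a. Heating cyclobutenone A5 with the ring E siloxyalkyne A6 gives, by ring opening to a vinylketene, ketene-alkyne cycloaddition, a second ring opening and a six-electron electrocyclisation, the salicylate A4.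
- Merits: the biaryl bond is present from the start as an aryl-alkyne bond, and the three ring A oxygens are born differentiated, with the only free hydroxyl on C8a. That control is as good as in the chosen plan and does not depend on oxidation potentials.
- Weak points: A5 is a strained, acidic four-membered keto ester of doubtful stability; A6 needs ynolate chemistry over several steps; the ethyl ether at C5 must later be removed beside the ring B methyl ether, and the dioxolane must be oxidised before flavone 2 can be built.
- Comparison: a ring that can be bought with the right oxygen pattern is built atom by atom, and the route would be clearly longer. The chosen plan obtains the same differentiation from the chelated hydroxyl and the acetyl group of 2.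

**Alternative 3:** Ring A is cut at C4a-C5. Thermolysis of the tert-butyl keto ester A8 gives an acylketene whose ketene carbon is attacked by the pyranone carbon that becomes C4a, closing ring A to the 8-aryl-5,7-dihydroxyflavone A7.
- Merits: A7 is a complete flavone 1 with the ring E ester, equivalent to 12 of the chosen route, and the aryl group is at C8 without ambiguity; no oxidation is involved.
- Weak points: A8 has a crowded benzylic carbon between a pyranone and a ketone and needs a long assembly. The acylketene can also be captured at oxygen by the neighbouring enol or the pyranone carbonyl, or dimerise, and the pyranone carbon is a weak nucleophile. The two free phenols of A7 must be protected again before flavone 2 is made.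
- Comparison: if A8 were easy to reach, this road would be shorter from ring A to flavone 1. As it stands, its ring closure is at least as speculative as the anodic coupling and has no known substitute that uses the same intermediates.

Key step: step 5

Assumption: the hydrogen-bonded hydroxyl ortho to an aryl ketone stays free under carbonate benzylation (used in steps 1 and 7); compound 10 and all reagents are purchased, and crude 5 is used directly.

## Route

**Step 1**
Reactants: 1 2,4,6-trihydroxyacetophenone
Product: 2 1-[2,4-bis(benzyloxy)-6-hydroxyphenyl]ethan-1-one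
Conditions: BnBr (2.1 equiv), K2CO3, DMF, rt
Reagents that add atoms: benzyl bromide, BrCc1ccccc1
Why: Williamson etherification; after the first ortho hydroxyl and the para hydroxyl are benzylated, the remaining ortho hydroxyl is held in a hydrogen bond to the ketone and is too weakly nucleophilic to react under carbonate conditions.

**Step 2**
Reactants: 3 methyl 4-hydroxybenzoate
Product: 4 methyl 4-[(methylsulfanyl)methoxy]benzoate
Conditions: NaH, DMF, 0 °C; then MeSCH2Cl, NaI (cat.), rt
Reagents that add atoms: chloromethyl methyl sulfide, ClCSC
Why: O-alkylation of the phenoxide with an activated alpha-chloro sulfide (Williamson type); the ester is inert.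

**Step 3**
Reactants: 4 methyl 4-[(methylsulfanyl)methoxy]benzoate
Product: 5 methyl 4-(chloromethoxy)benzoate
Conditions: SO2Cl2, CH2Cl2, 0 °C to rt; evaporate, use crude
Reagents that add atoms: sulfuryl chloride, O=S(=O)(Cl)Cl
Why: chlorinolysis of an O,S-acetal: S-chlorination gives a chlorosulfonium ion that loses methanesulfenyl chloride, and chloride captures the aryloxymethyl cation. The deactivated benzoate ring is not chlorinated, which is why the electrophile is made on this ring.

**Step 4**
Reactants: 2 1-[2,4-bis(benzyloxy)-6-hydroxyphenyl]ethan-1-one, 5 methyl 4-(chloromethoxy)benzoate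
Product: 6 methyl 4-{[2-acetyl-3,5-bis(benzyloxy)phenoxy]methoxy}benzoate
Conditions: 2, NaH (1.05 equiv), DMF, 0 °C; then crude 5, 0 °C to rt
Reagents that add atoms: none
Why: Williamson-type formation of a mixed diaryl formal; NaH breaks the chelate of 2, and the hard oxocarbenium-like chloromethyl ether reacts at the phenoxide oxygen, as in the methoxymethylation of ortho-hydroxyaryl ketones.

**Step 5**
Reactants: 6 methyl 4-{[2-acetyl-3,5-bis(benzyloxy)phenoxy]methoxy}benzoate
Product: 7 methyl 4-acetyl-1,3-bis(benzyloxy)dibenzo[d,f][1,3]dioxepine-10-carboxylate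
Conditions: boron-doped diamond anode, platinum cathode, undivided cell, Bu3NMe O3SOMe (0.1 M) in (CF3)2CHOH, constant current ca. 3 mA cm-2, ca. 2.2 F mol-1, 6 at ca. 10 mM, rt
Reagents that add atoms: none
Why: Proposed new method: ring A of 6 with its three alkoxy donors should be oxidised well before the ester-bearing ring E, and the fluorinated alcohol should keep the ring A radical cation alive long enough for the tethered ring E to attack it through the carbon ortho to the acetal oxygen, which is only meta to the ester; a second electron transfer and loss of two protons restore both arenes, while protons are reduced to H2 at the cathode. The closest known reaction type is the anodic intramolecular dehydrogenative coupling of two alkoxyarenes joined by a three-atom chain, which gives bridged biaryls with a seven-membered ring; the closest model for this tether is the palladium-catalysed closure of bromoaryl aryl formaldehyde acetals to the same dioxepine skeleton, and what is new is the use of an O-CH2-O tether in an anodic C-H/C-H coupling with a benzoate ring as the attacking partner. The dioxepine ring closes by direct attack of one arene carbon on the other, a 1,7-closure in which the new biaryl bond is itself the ring-closing bond and the only ring size the tether allows. No stereocentre is formed and the bridged biaryl axis is not configurationally stable. Site selectivity on ring A is secured because the acetyl group occupies the other position ortho to the acetal oxygen and C6 lies para to it, out of reach; on ring E the two ortho carbons are equivalent by symmetry. Selectivity against intermolecular coupling of two ring A units rests on dilution and on the acetyl group, which lowers the nucleophilicity of neutral ring A; protection of 7 against further oxidation rests on the hydrogen-bonding solvent and on stopping at about two electrons per molecule.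

**Step 6**
Reactants: 7 methyl 4-acetyl-1,3-bis(benzyloxy)dibenzo[d,f][1,3]dioxepine-10-carboxylate
Product: 8 methyl 3-[3-acetyl-4,6-bis(benzyloxy)-2-hydroxyphenyl]-4-hydroxybenzoate
Conditions: conc. HCl (cat.), MeOH-THF, 55 °C
Reagents that add atoms: none
Why: acid-catalysed transacetalisation, the same reaction that removes methoxymethyl ethers from phenols; the ring A phenol, a good leaving group because of its ortho acetyl group, should leave first, and methanol carries the CH2 off as dimethoxymethane so that it cannot alkylate ring A. Benzyl ethers, methyl ester and the hindered ketone tolerate methanolic HCl.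

**Step 7**
Reactants: 8 methyl 3-[3-acetyl-4,6-bis(benzyloxy)-2-hydroxyphenyl]-4-hydroxybenzoate
Product: 9 methyl 3-[3-acetyl-4,6-bis(benzyloxy)-2-hydroxyphenyl]-4-(benzyloxy)benzoate
Conditions: BnBr (1.1 equiv), K2CO3, acetone, reflux
Reagents that add atoms: benzyl bromide, BrCc1ccccc1
Why: Williamson etherification of the acidic ring E phenol (para to the ester); the ring A hydroxyl is chelated to the acetyl group and flanked on both sides, so it should stay free exactly as in step 1.

**Step 8**
Reactants: 9 methyl 3-[3-acetyl-4,6-bis(benzyloxy)-2-hydroxyphenyl]-4-(benzyloxy)benzoate, 10 4-(benzyloxy)-3-methoxybenzaldehyde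
Product: 11 3-{3-[(2E)-3-[4-(benzyloxy)-3-methoxyphenyl]prop-2-enoyl]-4,6-bis(benzyloxy)-2-hydroxyphenyl}-4-(benzyloxy)benzoic acid
Conditions: 10 (1.5 equiv), KOH (aq., excess), EtOH-THF, rt to 45 °C; then aq. HCl to pH 2
Reagents that add atoms: potassium hydroxide (aqueous), [K+].[OH-]
Why: Claisen-Schmidt condensation at the unhindered acetyl methyl group gives the thermodynamically preferred E enone, and the excess hydroxide saponifies the methyl ester in the same operation. Any flavanone formed by ring closure of the chalcone is carried into step 9, where it is oxidised to the same product.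

**Step 9**
Reactants: 11 3-{3-[(2E)-3-[4-(benzyloxy)-3-methoxyphenyl]prop-2-enoyl]-4,6-bis(benzyloxy)-2-hydroxyphenyl}-4-(benzyloxy)benzoic acid
Product: 12 4-(benzyloxy)-3-{5,7-bis(benzyloxy)-2-[4-(benzyloxy)-3-methoxyphenyl]-4-oxo-4H-chromen-8-yl}benzoic acid
Conditions: I2 (10 mol%), DMSO, 120 °C
Reagents that add atoms: none
Why: iodine-catalysed oxidative cyclisation of a 2'-hydroxychalcone: oxa-Michael closure (6-endo-trig) to the flavanone, alpha-iodination and loss of HI, with DMSO re-oxidising HI to iodine. The carboxylic acid and aryl ethers are spectators.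

**Step 10**
Reactants: 12 4-(benzyloxy)-3-{5,7-bis(benzyloxy)-2-[4-(benzyloxy)-3-methoxyphenyl]-4-oxo-4H-chromen-8-yl}benzoic acid, 2 1-[2,4-bis(benzyloxy)-6-hydroxyphenyl]ethan-1-one
Product: 13 2-acetyl-3,5-bis(benzyloxy)phenyl 4-(benzyloxy)-3-{5,7-bis(benzyloxy)-2-[4-(benzyloxy)-3-methoxyphenyl]-4-oxo-4H-chromen-8-yl}benzoate
Conditions: DCC, DMAP (cat.), CH2Cl2, rt
Reagents that add atoms: none
Why: Steglich esterification; the acylpyridinium formed from the O-acylisourea is reactive enough for the chelated phenol of 2, and the carbodiimide avoids acid chloride reagents that could attack the pyranone carbonyl.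

**Step 11**
Reactants: 13 2-acetyl-3,5-bis(benzyloxy)phenyl 4-(benzyloxy)-3-{5,7-bis(benzyloxy)-2-[4-(benzyloxy)-3-methoxyphenyl]-4-oxo-4H-chromen-8-yl}benzoate
Product: 15 5,7-bis(benzyloxy)-8-{2-(benzyloxy)-5-[5,7-bis(benzyloxy)-4-oxo-4H-chromen-2-yl]phenyl}-2-[4-(benzyloxy)-3-methoxyphenyl]-4H-chromen-4-one, via 1,3-diketone 14 (not isolated)
Conditions: LiN(SiMe3)2 (3 equiv), THF, -78 to 0 °C; AcOH quench, solvent exchange; p-TsOH·H2O (cat.), toluene, 90 °C
Reagents that add atoms: none
Why: Baker-Venkataraman rearrangement: the ketone enolate attacks the neighbouring aryl ester carbonyl through a six-membered transition state to give the 1,3-diketone 14. Acid then closes ring F by attack of the phenol on the enolised diketone and loss of water.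

**Step 12**
Reactants: 15 5,7-bis(benzyloxy)-8-{2-(benzyloxy)-5-[5,7-bis(benzyloxy)-4-oxo-4H-chromen-2-yl]phenyl}-2-[4-(benzyloxy)-3-methoxyphenyl]-4H-chromen-4-one
Product: 16 5,7-dihydroxy-8-[5-(5,7-dihydroxy-4-oxo-4H-chromen-2-yl)-2-hydroxyphenyl]-2-(4-hydroxy-3-methoxyphenyl)-4H-chromen-4-one
Conditions: H2 (1 atm), Pd/C (10 wt% palladium metal on carbon), THF-MeOH, rt
Reagents that add atoms: none
Why: hydrogenolysis of six aryl benzyl ethers; the aryl methyl ether is inert and the conjugated pyranone double bonds are normally kept under one atmosphere of hydrogen at room temperature if the reaction is stopped when debenzylation is complete.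

## Compound list

1 | 2,4,6-trihydroxyacetophenone | CC(=O)c1c(O)cc(O)cc1O | starting material
2 | 1-[2,4-bis(benzyloxy)-6-hydroxyphenyl]ethan-1-one | CC(=O)c1c(O)cc(OCc2ccccc2)cc1OCc1ccccc1 | intermediate
3 | methyl 4-hydroxybenzoate | COC(=O)c1ccc(O)cc1 | starting material
4 | methyl 4-[(methylsulfanyl)methoxy]benzoate | COC(=O)c1ccc(OCSC)cc1 | intermediate
5 | methyl 4-(chloromethoxy)benzoate | COC(=O)c1ccc(OCCl)cc1 | intermediate
6 | methyl 4-{[2-acetyl-3,5-bis(benzyloxy)phenoxy]methoxy}benzoate | COC(=O)c1ccc(OCOc2cc(OCc3ccccc3)cc(OCc3ccccc3)c2C(C)=O)cc1 | intermediate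
7 | methyl 4-acetyl-1,3-bis(benzyloxy)dibenzo[d,f][1,3]dioxepine-10-carboxylate | COC(=O)c1ccc2OCOc3c(C(C)=O)c(OCc4ccccc4)cc(OCc4ccccc4)c3-c2c1 | intermediate
8 | methyl 3-[3-acetyl-4,6-bis(benzyloxy)-2-hydroxyphenyl]-4-hydroxybenzoate | COC(=O)c1ccc(O)c(-c2c(O)c(C(C)=O)c(OCc3ccccc3)cc2OCc2ccccc2)c1 | intermediate
9 | methyl 3-[3-acetyl-4,6-bis(benzyloxy)-2-hydroxyphenyl]-4-(benzyloxy)benzoate | COC(=O)c1ccc(OCc2ccccc2)c(-c2c(O)c(C(C)=O)c(OCc3ccccc3)cc2OCc2ccccc2)c1 | intermediate
10 | 4-(benzyloxy)-3-methoxybenzaldehyde | COc1cc(C=O)ccc1OCc1ccccc1 | starting material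
11 | 3-{3-[(2E)-3-[4-(benzyloxy)-3-methoxyphenyl]prop-2-enoyl]-4,6-bis(benzyloxy)-2-hydroxyphenyl}-4-(benzyloxy)benzoic acid | COc1cc(/C=C/C(=O)c2c(O)c(-c3cc(C(=O)O)ccc3OCc3ccccc3)c(OCc3ccccc3)cc2OCc2ccccc2)ccc1OCc1ccccc1 | intermediate
12 | 4-(benzyloxy)-3-{5,7-bis(benzyloxy)-2-[4-(benzyloxy)-3-methoxyphenyl]-4-oxo-4H-chromen-8-yl}benzoic acid | COc1cc(-c2cc(=O)c3c(OCc4ccccc4)cc(OCc4ccccc4)c(-c4cc(C(=O)O)ccc4OCc4ccccc4)c3o2)ccc1OCc1ccccc1 | intermediate
13 | 2-acetyl-3,5-bis(benzyloxy)phenyl 4-(benzyloxy)-3-{5,7-bis(benzyloxy)-2-[4-(benzyloxy)-3-methoxyphenyl]-4-oxo-4H-chromen-8-yl}benzoate | COc1cc(-c2cc(=O)c3c(OCc4ccccc4)cc(OCc4ccccc4)c(-c4cc(C(=O)Oc5cc(OCc6ccccc6)cc(OCc6ccccc6)c5C(C)=O)ccc4OCc4ccccc4)c3o2)ccc1OCc1ccccc1 | intermediate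
14 | 1-[2,4-bis(benzyloxy)-6-hydroxyphenyl]-3-(4-(benzyloxy)-3-{5,7-bis(benzyloxy)-2-[4-(benzyloxy)-3-methoxyphenyl]-4-oxo-4H-chromen-8-yl}phenyl)propane-1,3-dione | COc1cc(-c2cc(=O)c3c(OCc4ccccc4)cc(OCc4ccccc4)c(-c4cc(C(=O)CC(=O)c5c(O)cc(OCc6ccccc6)cc5OCc5ccccc5)ccc4OCc4ccccc4)c3o2)ccc1OCc1ccccc1 | intermediate
15 | 5,7-bis(benzyloxy)-8-{2-(benzyloxy)-5-[5,7-bis(benzyloxy)-4-oxo-4H-chromen-2-yl]phenyl}-2-[4-(benzyloxy)-3-methoxyphenyl]-4H-chromen-4-one | COc1cc(-c2cc(=O)c3c(OCc4ccccc4)cc(OCc4ccccc4)c(-c4cc(-c5cc(=O)c6c(OCc7ccccc7)cc(OCc7ccccc7)cc6o5)ccc4OCc4ccccc4)c3o2)ccc1OCc1ccccc1 | intermediate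
16 | 5,7-dihydroxy-8-[5-(5,7-dihydroxy-4-oxo-4H-chromen-2-yl)-2-hydroxyphenyl]-2-(4-hydroxy-3-methoxyphenyl)-4H-chromen-4-one | COc1cc(-c2cc(=O)c3c(O)cc(O)c(-c4cc(-c5cc(=O)c6c(O)cc(O)cc6o5)ccc4O)c3o2)ccc1O | target

## Step count and risks

Total steps: 12. Longest linear sequence: 11 steps (3 to 16 through steps 2 to 12); the branch from 1 joins at step 4 and again at step 10.

**Step 5 (key step, proposed new method).** The attack of the deactivated ring E on the ring A radical cation may be too slow. Competing processes are coupling between ring A units of two molecules, oxidative loss of benzyl groups through the radical cation, and oxidation at the acetal CH2. The fallback uses the known palladium-catalysed direct arylation on the same tether; it sets out from 2 and comes back at 7.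
- Methyl 3-bromo-4-hydroxybenzoate F1 is taken through the chemistry of steps 2 and 3 to methyl 3-bromo-4-[(methylsulfanyl)methoxy]benzoate F2 and methyl 3-bromo-4-(chloromethoxy)benzoate F3.
- The sodium salt of 2 is alkylated with F3 to give methyl 4-{[2-acetyl-3,5-bis(benzyloxy)phenoxy]methoxy}-3-bromobenzoate F4.
- Pd(OAc)2, PCy3·HBF4, K2CO3 and pivalic acid in N,N-dimethylacetamide at 110 °C should close the ring. Zerovalent palladium formed in the flask inserts into the C-Br bond, carboxylate-assisted metalation takes place at the only C-H of ring A within reach (C8), and reductive elimination gives 7.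

**Step 6.** Solvolysis of a formal flanked by two aryl oxygens may be slow. Forcing the acid would start to remove benzyl groups, first the one beside the acetyl group, or let the released one-carbon electrophile add to C6 of ring A. The fallback changes the mode of cleavage from Brønsted-acid solvolysis to boron-halide opening; it sets out from 7 and comes back at 8. Me2BBr in CH2Cl2 at -78 °C should bind the ring A oxygen and the ketone and deliver bromide to the CH2, giving methyl 3-[3-acetyl-4,6-bis(benzyloxy)-2-hydroxyphenyl]-4-(bromomethoxy)benzoate F5 (written with its ring A oxygen as the free phenol). F5 is hydrolysed on work-up with aqueous NaHCO3 to 8, with no free cation near ring A.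

**Step 9.** Hydrogen iodide formed at 120 °C may remove the C5 benzyl group peri to the carbonyl, or iodine may substitute C6 of ring A; the preceding aldol at a crowded ketone may also be sluggish. The fallback builds ring C by acyl transfer instead and bypasses steps 8 and 9; it sets out from 9 and comes back at 12.
- The sodium salt of 9 (NaH, THF) is acylated with 4-(benzyloxy)-3-methoxybenzoyl chloride F6 to give methyl 3-{3-acetyl-4,6-bis(benzyloxy)-2-[4-(benzyloxy)-3-methoxybenzoyloxy]phenyl}-4-(benzyloxy)benzoate F7.
- Baker-Venkataraman rearrangement with LiN(SiMe3)2 gives methyl 4-(benzyloxy)-3-(4,6-bis(benzyloxy)-3-{3-[4-(benzyloxy)-3-methoxyphenyl]-3-oxopropanoyl}-2-hydroxyphenyl)benzoate F8.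
- Cyclodehydration with p-TsOH gives methyl 4-(benzyloxy)-3-{5,7-bis(benzyloxy)-2-[4-(benzyloxy)-3-methoxyphenyl]-4-oxo-4H-chromen-8-yl}benzoate F9.
- LiOH in THF-water gives 12.

**Step 12.** The pyranone double bonds may be reduced to flavanones once the benzyl groups are gone, or debenzylation may stall because partly deprotected material precipitates on the catalyst. The fallback replaces hydrogenolysis by Lewis-acid debenzylation and goes from 15 directly to 16: BCl3 with pentamethylbenzene as benzyl cation scavenger in CH2Cl2 at -78 °C, conditions under which an aryl methyl ether that is not next to a carbonyl group should stay intact.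

## Further compounds

F1 | step 5 | methyl 3-bromo-4-hydroxybenzoate | COC(=O)c1ccc(O)c(Br)c1
F2 | step 5 | methyl 3-bromo-4-[(methylsulfanyl)methoxy]benzoate | COC(=O)c1ccc(OCSC)c(Br)c1
F3 | step 5 | methyl 3-bromo-4-(chloromethoxy)benzoate | COC(=O)c1ccc(OCCl)c(Br)c1
F4 | step 5 | methyl 4-{[2-acetyl-3,5-bis(benzyloxy)phenoxy]methoxy}-3-bromobenzoate | COC(=O)c1ccc(OCOc2cc(OCc3ccccc3)cc(OCc3ccccc3)c2C(C)=O)c(Br)c1
F5 | step 6 | methyl 3-[3-acetyl-4,6-bis(benzyloxy)-2-hydroxyphenyl]-4-(bromomethoxy)benzoate | COC(=O)c1ccc(OCBr)c(-c2c(O)c(C(C)=O)c(OCc3ccccc3)cc2OCc2ccccc2)c1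
F6 | step 9 | 4-(benzyloxy)-3-methoxybenzoyl chloride | COc1cc(C(Cl)=O)ccc1OCc1ccccc1
F7 | step 9 | methyl 3-{3-acetyl-4,6-bis(benzyloxy)-2-[4-(benzyloxy)-3-methoxybenzoyloxy]phenyl}-4-(benzyloxy)benzoate | COC(=O)c1ccc(OCc2ccccc2)c(-c2c(OC(=O)c3ccc(OCc4ccccc4)c(OC)c3)c(C(C)=O)c(OCc3ccccc3)cc2OCc2ccccc2)c1
F8 | step 9 | methyl 4-(benzyloxy)-3-(4,6-bis(benzyloxy)-3-{3-[4-(benzyloxy)-3-methoxyphenyl]-3-oxopropanoyl}-2-hydroxyphenyl)benzoate | COC(=O)c1ccc(OCc2ccccc2)c(-c2c(O)c(C(=O)CC(=O)c3ccc(OCc4ccccc4)c(OC)c3)c(OCc3ccccc3)cc2OCc2ccccc2)c1
F9 | step 9 | methyl 4-(benzyloxy)-3-{5,7-bis(benzyloxy)-2-[4-(benzyloxy)-3-methoxyphenyl]-4-oxo-4H-chromen-8-yl}benzoate | COC(=O)c1ccc(OCc2ccccc2)c(-c2c(OCc3ccccc3)cc(OCc3ccccc3)c3c(=O)cc(-c4ccc(OCc5ccccc5)c(OC)c4)oc23)c1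
F0 | step 12 | none | none
A1 | alternative 1 | 5,7-bis(benzyloxy)-8-{5-[5,7-bis(benzyloxy)-4-oxo-4H-chromen-2-yl]-2-[(tert-butyldimethylsilyl)oxy]phenyl}-2-[4-(benzyloxy)-3-methoxyphenyl]-4H-chromen-4-one | COc1cc(-c2cc(=O)c3c(OCc4ccccc4)cc(OCc4ccccc4)c(-c4cc(-c5cc(=O)c6c(OCc7ccccc7)cc(OCc7ccccc7)cc6o5)ccc4O[Si](C)(C)C(C)(C)C)c3o2)ccc1OCc1ccccc1
A2 | alternative 1 | 5,7-bis(benzyloxy)-2-[4-(benzyloxy)-3-methoxyphenyl]-8-{(1Z)-2-[(tert-butyldimethylsilyl)oxy]buta-1,3-dien-1-yl}-4H-chromen-4-one | COc1cc(-c2cc(=O)c3c(OCc4ccccc4)cc(OCc4ccccc4)c(/C=C(\O[Si](C)(C)C(C)(C)C)C=C)c3o2)ccc1OCc1ccccc1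
A3 | alternative 1 | 5,7-bis(benzyloxy)-2-ethynyl-4H-chromen-4-one | C#Cc1cc(=O)c2c(OCc3ccccc3)cc(OCc3ccccc3)cc2o1
A4 | alternative 2 | methyl 3-[2-(benzyloxy)-5-(1,3-dioxolan-2-yl)phenyl]-6-ethoxy-2-hydroxy-4-[(triisopropylsilyl)oxy]benzoate | CCOc1cc(O[Si](C(C)C)(C(C)C)C(C)C)c(-c2cc(C3OCCO3)ccc2OCc2ccccc2)c(O)c1C(=O)OC
A5 | alternative 2 | methyl 2-ethoxy-4-oxocyclobut-2-ene-1-carboxylate (racemic) | CCOC1=CC(=O)C1C(=O)OC
A6 | alternative 2 | ({[2-(benzyloxy)-5-(1,3-dioxolan-2-yl)phenyl]ethynyl}oxy)triisopropylsilane | CC(C)[Si](OC#Cc1cc(C2OCCO2)ccc1OCc1ccccc1)(C(C)C)C(C)C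
A7 | alternative 3 | methyl 4-(benzyloxy)-3-{2-[4-(benzyloxy)-3-methoxyphenyl]-5,7-dihydroxy-4-oxo-4H-chromen-8-yl}benzoate | COc1cc(-c2cc(=O)c3c(O)cc(O)c(-c4cc(C(=O)OC)ccc4OCc4ccccc4)c3o2)ccc1OCc1ccccc1
A8 | alternative 3 | tert-butyl 4-[2-(benzyloxy)-5-(methoxycarbonyl)phenyl]-4-{6-[4-(benzyloxy)-3-methoxyphenyl]-4-oxo-4H-pyran-2-yl}-3-oxobutanoate (racemic) | COc1cc(-c2cc(=O)cc(C(C(=O)CC(=O)OC(C)(C)C)c3cc(C(=O)OC)ccc3OCc3ccccc3)o2)ccc1OCc1ccccc1
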